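**Plan**

- Cuts: (a) the ester between the central carboxyl of isocitrate A and O-15′ of unit B; (b) both C11–O(isocitrate) ether bonds; (c) in each decalin the ring-fusion bond C5–C10 together with C8–C9; (d) the C2–C3 bond of each isocitrate (propane numbering), back to (R)-malic acid.
- Enabling feature: ring B is a cyclohexane with cis one-carbon arms on C8 (C12) and C9 (C11) beside the methyl-bearing quaternary C10. It is therefore the adduct of an (E)-3-methylenoyl dienophile C9=C10 (C11 as carbonyl) and a diene C5=C6–C7=C8–C12, with the chain C1–C4 of ring A as the tether.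
- Forward: an acyclic triene closes rings A and B in one intramolecular Diels–Alder reaction, then lactone, selenide and 8(12)-methylene follow. One cycloadduct serves unit B (O-15 kept) and unit A (C15 deoxygenated to the gem-dimethyl group).
- Each drimane aldehyde is joined to the isocitrate by reductive etherification, the two halves by esterification, and the carboxyls are then freed.
- Stereochemistry: C4 from asymmetric epoxidation and a stereospecific 1,2-shift; C5, C9 and C10 from the auxiliary-controlled endo cycloaddition of the E-dienophile; isocitrate C1 from (R)-malic acid and C2 from anti alkylation of its alkoxide enolate.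

Key step: step 11

Remark: bicyclic compounds carry drimane numbering (C11 on C9, C12 on C8, C15 = the 4α carbon; all have 5α-H, 9α-H, 10β-CH3); isocitrates carry propane-1,2,3-tricarboxylate numbering (C1 bears the oxygen).

**Route**

Step 1
Reactants: 1 5-chloropent-1-yne
Product: 3 (2E)-6-chloro-3-methylhex-2-en-1-ol, via alkenylalane 2 (not isolated)
Conditions: Me3Al (2 equiv), Cp2ZrCl2 (0.2 equiv), CH2Cl2, 0 °C to rt; n-BuLi, THF, −78 °C; (CH2O)n, rt; aq. HCl
Reagents that add atoms: trimethylaluminium C[Al](C)C; formaldehyde (as paraformaldehyde) C=O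
Why: Negishi zirconium-catalysed carboalumination adds CH3 and Al syn across the terminal alkyne with Al at the terminus, and the derived alanate is hydroxymethylated with retention, so only the E-trisubstituted allylic alcohol should form.

Step 2
Reactants: 3 (2E)-6-chloro-3-methylhex-2-en-1-ol
Product: 4 [(2S,3S)-3-(3-chloropropyl)-3-methyloxiran-2-yl]methanol
Conditions: Ti(OiPr)4 (10 mol%), L-(+)-diethyl tartrate (12 mol%), t-BuOOH, 4 Å MS, CH2Cl2, −20 °C
Reagents that add atoms: tert-butyl hydroperoxide CC(C)(C)OO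
Why: Sharpless asymmetric epoxidation of an E-3-methylalk-2-en-1-ol with the L-(+)-tartrate ligand delivers oxygen to the face that gives the (2S,3S)-epoxide, as with geraniol.

Step 3
Reactants: 4 [(2S,3S)-3-(3-chloropropyl)-3-methyloxiran-2-yl]methanol
Product: 5 tert-butyl{[(2S,3S)-3-(3-chloropropyl)-3-methyloxiran-2-yl]methoxy}dimethylsilane
Conditions: TBSCl, imidazole, DMF, rt
Reagents that add atoms: tert-butylchlorodimethylsilane CC(C)(C)[Si](C)(C)Cl
Why: Standard silylation of the primary alcohol provides the siloxymethyl group that migrates in step 4 and later protects O-15.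

Step 4
Reactants: 5 tert-butyl{[(2S,3S)-3-(3-chloropropyl)-3-methyloxiran-2-yl]methoxy}dimethylsilane
Product: 6 (2S)-2-[(tert-butyldimethylsilyloxy)methyl]-5-chloro-2-methylpentanal
Conditions: MeAl(OAr)2 (2 equiv; Ar = 4-bromo-2,6-di-tert-butylphenyl, from Me3Al and 2 ArOH), CH2Cl2, −78 °C; water
Reagents that add atoms: none
Why: In this Lewis-acid rearrangement of an epoxy silyl ether to a β-siloxy aldehyde, the bulky aluminium aryloxide opens the tertiary C–O bond and the siloxymethyl group migrates anti to it with inversion, so the epoxide chirality becomes the quaternary centre (future C4, CH3 β and CH2O α).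

Step 5
Reactants: 6 (2S)-2-[(tert-butyldimethylsilyloxy)methyl]-5-chloro-2-methylpentanal; 7 triethyl 4-phosphonocrotonate
Product: 8 ethyl (2E,4E,6R)-6-[(tert-butyldimethylsilyloxy)methyl]-9-chloro-6-methylnona-2,4-dienoate
Conditions: LiN(SiMe3)2, THF, −78 °C to 0 °C
Reagents that add atoms: none
Why: Vinylogous Horner–Wadsworth–Emmons olefination of a non-enolisable aldehyde with a stabilised phosphonate should give the (2E,4E)-dienoate.

Step 6
Reactants: 8 ethyl (2E,4E,6R)-6-[(tert-butyldimethylsilyloxy)methyl]-9-chloro-6-methylnona-2,4-dienoate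
Product: 9 (2E,4E,6R)-6-[(tert-butyldimethylsilyloxy)methyl]-9-chloro-6-methylnona-2,4-dien-1-ol
Conditions: i-Bu2AlH (2.5 equiv), CH2Cl2, −78 °C; aq. potassium sodium tartrate
Reagents that add atoms: none
Why: 1,2-Reduction of the conjugated ester by the aluminium hydride at low temperature gives the dienyl alcohol and leaves the alkyl chloride and silyl ether untouched.

Step 7
Reactants: 9 (2E,4E,6R)-6-[(tert-butyldimethylsilyloxy)methyl]-9-chloro-6-methylnona-2,4-dien-1-ol
Product: 10 (2E,4E,6R)-1-(benzyloxy)-6-[(tert-butyldimethylsilyloxy)methyl]-9-chloro-6-methylnona-2,4-diene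
Conditions: NaH, BnBr, Bu4NI (cat.), THF, 0 °C to rt
Reagents that add atoms: benzyl bromide BrCc1ccccc1
Why: Williamson benzylation of the allylic alkoxide is much faster than attack on the alkyl chloride, and benzyl is chosen because it is removed by the hydrogenation of step 12.

Step 8
Reactants: 10 (2E,4E,6R)-1-(benzyloxy)-6-[(tert-butyldimethylsilyloxy)methyl]-9-chloro-6-methylnona-2,4-diene; 11 methyl but-2-ynoate
Product: 13 methyl (2E,7R,8E,10E)-12-(benzyloxy)-7-[(tert-butyldimethylsilyloxy)methyl]-3,7-dimethyldodeca-2,8,10-trienoate, via Grignard reagent 12 (not isolated)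
Conditions: Mg, THF, reflux; CuBr·SMe2 (1 equiv), THF/Me2S, −45 °C; 11, −78 °C; aq. NH4Cl
Reagents that add atoms: none
Why: Syn-carbocupration of the 2-alkynoate by the organocopper reagent at −78 °C and protonation with retention place the new chain trans to the ester, giving the E-enoate with CH3 cis to CO2Me.

Step 9
Reactants: 13 methyl (2E,7R,8E,10E)-12-(benzyloxy)-7-[(tert-butyldimethylsilyloxy)methyl]-3,7-dimethyldodeca-2,8,10-trienoate
Product: 14 (2E,7R,8E,10E)-12-(benzyloxy)-7-[(tert-butyldimethylsilyloxy)methyl]-3,7-dimethyldodeca-2,8,10-trienoic acid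
Conditions: LiOH, THF/MeOH/H2O, 50 °C; aq. HCl to pH 3
Reagents that add atoms: lithium hydroxide [Li+].[OH-]
Why: Saponification of the conjugated methyl ester proceeds without touching the silyl and benzyl ethers or the alkene geometry.

Step 10
Reactants: 14 (2E,7R,8E,10E)-12-(benzyloxy)-7-[(tert-butyldimethylsilyloxy)methyl]-3,7-dimethyldodeca-2,8,10-trienoic acid; 15 (S)-4-benzyloxazolidin-2-one
Product: 17 (4S)-4-benzyl-3-[(2E,7R,8E,10E)-12-(benzyloxy)-7-[(tert-butyldimethylsilyloxy)methyl]-3,7-dimethyldodeca-2,8,10-trienoyl]oxazolidin-2-one, via mixed pivalic anhydride 16 (not isolated)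
Conditions: t-BuCOCl, Et3N, THF, −20 °C; then 15, LiCl, rt
Reagents that add atoms: none
Why: N-Acylation of the oxazolidinone through the mixed pivalic anhydride (LiCl/Et3N variant) installs the chelating chiral imide without isomerising the E-enoyl group.

Step 11
Reactants: 17 (4S)-4-benzyl-3-[(2E,7R,8E,10E)-12-(benzyloxy)-7-[(tert-butyldimethylsilyloxy)methyl]-3,7-dimethyldodeca-2,8,10-trienoyl]oxazolidin-2-one
Product: 18 (4S)-4-benzyl-3-[12-(benzyloxy)-15-(tert-butyldimethylsilyloxy)-8αH-drim-6-en-11-oyl]oxazolidin-2-one (trans-decalin; C11 and C12 both β)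
Conditions: Me2AlCl (2.5 equiv), CH2Cl2, −30 °C to 0 °C; 1 M HCl
Reagents that add atoms: none
Why: Me2AlCl forms the cationic bidentate chelate of the imide (both carbonyls on aluminium, enoyl s-cis), which lowers the dienophile LUMO so that the tethered (E,E)-diene adds in a concerted, asynchronous [4π+2π] cycloaddition, the closest known reaction type being the Lewis-acid-promoted intramolecular Diels–Alder reaction of N-trienoyl oxazolidinones. Ring B is the new cyclohexene, closed by the two new bonds C5–C10 and C8–C9 (suprafacial on both partners), and ring A is closed in the same event by C5–C10 alone, the four-carbon chain C1–C4 tying the diene terminus C5 to the dienophile carbon C10 (six-membered, tether exo). C9 and C10 are set by the auxiliary, whose benzyl group blocks one face of the chelate so that the diene adds to the Cα-si face, and by the E geometry, which keeps C11 and the C10 methyl cis. C5 and C8 are set by the carbonyl-endo transition state, in which the tether lies anti (trans ring fusion, 5α-H) and the E,E-diene puts C12 cis to C11 (this C8 centre is erased in steps 15 and 22). The step needs endo over exo and auxiliary-face selectivity, both secured by the rigid chelate and reinforced by the C4 centre, whose methyl takes the axial position syn to the C10 methyl while the larger silyloxymethyl group stays equatorial (matched case).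

Step 12
Reactants: 18 (4S)-4-benzyl-3-[12-(benzyloxy)-15-(tert-butyldimethylsilyloxy)-8αH-drim-6-en-11-oyl]oxazolidin-2-one
Product: 20 15-(tert-butyldimethylsilyloxy)-8αH-driman-11,12-olide (cis-fused γ-lactone; C11 carbonyl), via hydroxy imide 19 (not isolated)
Conditions: H2 (1 atm), 10% Pd/C, EtOAc, rt; filter; DBU (cat.), CH2Cl2, rt
Reagents that add atoms: none
Why: Heterogeneous hydrogenation saturates C6=C7 and cleaves the benzyl ether, and the freed 12-OH, cis to the C9 acyl group, lactonises onto the activated imide carbonyl and expels the auxiliary for recovery (any epimerisation at C8 would be harmless because C8 later becomes sp2).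

Step 13
Reactants: 20 15-(tert-butyldimethylsilyloxy)-8αH-driman-11,12-olide
Product: 21 15-(tert-butyldimethylsilyloxy)-12-(phenylselanyl)-8αH-driman-11-oic acid
Conditions: PhSeH, NaH, 18-crown-6, THF, 65 °C; aq. HCl
Reagents that add atoms: benzeneselenol [SeH]c1ccccc1
Why: SN2 opening of the γ-lactone at its primary O-alkyl carbon C12 by the soft selenolate installs the selenide and frees the C11 carboxyl without touching a stereocentre.

Step 14
Reactants: 21 15-(tert-butyldimethylsilyloxy)-12-(phenylselanyl)-8αH-driman-11-oic acid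
Product: 22 15-(tert-butyldimethylsilyloxy)-12-(phenylselanyl)-8αH-driman-11-ol
Conditions: BH3·THF, THF, 0 °C to rt; MeOH
Reagents that add atoms: none
Why: Borane reduces the carboxylic acid chemoselectively to the primary alcohol while the selenide and silyl ether are inert.

Step 15
Reactants: 22 15-(tert-butyldimethylsilyloxy)-12-(phenylselanyl)-8αH-driman-11-ol
Product: 24 15-(tert-butyldimethylsilyloxy)drim-8(12)-en-11-ol, via selenoxide 23 (not isolated)
Conditions: mCPBA (1.0 equiv), CH2Cl2, −78 °C; then i-Pr2NH, 40 °C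
Reagents that add atoms: none
Why: Selenoxide syn-elimination can only use H8, the single β-hydrogen, so the 8(12)-exocyclic alkene should form regiospecifically, with the amine trapping the selenenic acid.

Step 16
Reactants: 24 15-(tert-butyldimethylsilyloxy)drim-8(12)-en-11-ol
Product: 25 15-(tert-butyldimethylsilyloxy)drim-8(12)-en-11-al
Conditions: Dess–Martin periodinane, NaHCO3, CH2Cl2, 0 °C
Reagents that add atoms: none
Why: Buffered Dess–Martin oxidation gives the β,γ-unsaturated aldehyde under neutral conditions that should avoid double-bond migration and epimerisation at C9.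

Step 17
Reactants: 20 15-(tert-butyldimethylsilyloxy)-8αH-driman-11,12-olide
Product: 26 15-hydroxy-8αH-driman-11,12-olide
Conditions: HF·pyridine, THF, 0 °C to rt
Reagents that add atoms: none
Why: Fluoride-mediated cleavage of the primary silyl ether leaves the lactone intact and frees O-15 for removal in unit A.

Step 18
Reactants: 26 15-hydroxy-8αH-driman-11,12-olide
Product: 27 O-(11-oxo-8αH-driman-11,12-olid-15-yl) O-phenyl thiocarbonate
Conditions: PhOC(S)Cl, pyridine, DMAP (cat.), CH2Cl2, rt
Reagents that add atoms: O-phenyl chlorothionoformate S=C(Cl)Oc1ccccc1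
Why: Acylation of the neopentyl primary alcohol to the phenyl thionocarbonate sets up radical deoxygenation under neutral conditions.

Step 19
Reactants: 27 O-(11-oxo-8αH-driman-11,12-olid-15-yl) O-phenyl thiocarbonate
Product: 28 8αH-driman-11,12-olide
Conditions: Bu3SnH, AIBN (cat.), toluene, 110 °C
Reagents that add atoms: none
Why: In this Barton–McCombie deoxygenation the stannyl radical adds to C=S, β-scission gives the primary neopentyl radical, which cannot rearrange, and hydrogen transfer completes the gem-dimethyl group of unit A.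

Step 20
Reactants: 28 8αH-driman-11,12-olide
Product: 29 12-(phenylselanyl)-8αH-driman-11-oic acid
Conditions: PhSeH, NaH, 18-crown-6, THF, 65 °C; aq. HCl
Reagents that add atoms: benzeneselenol [SeH]c1ccccc1
Why: The same selenolate SN2 lactone opening as in step 13 places selenium on C12 and frees the C11 acid.

Step 21
Reactants: 29 12-(phenylselanyl)-8αH-driman-11-oic acid
Product: 30 12-(phenylselanyl)-8αH-driman-11-ol
Conditions: BH3·THF, THF, 0 °C to rt; MeOH
Reagents that add atoms: none
Why: Chemoselective borane reduction of the acid to the primary alcohol as in step 14.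

Step 22
Reactants: 30 12-(phenylselanyl)-8αH-driman-11-ol
Product: 32 (+)-albicanol (drim-8(12)-en-11-ol), via selenoxide 31 (not isolated)
Conditions: mCPBA (1.0 equiv), CH2Cl2, −78 °C; then i-Pr2NH, 40 °C
Reagents that add atoms: none
Why: Selenoxide syn-elimination through H8 gives the exocyclic methylene regiospecifically, as in step 15.

Step 23
Reactants: 32 (+)-albicanol
Product: 33 albicanal (drim-8(12)-en-11-al)
Conditions: Dess–Martin periodinane, NaHCO3, CH2Cl2, 0 °C
Reagents that add atoms: none
Why: Buffered Dess–Martin oxidation to the aldehyde as in step 16.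

Step 24
Reactants: 34 (R)-malic acid
Product: 36 (3R)-3-hydroxy-4-methoxy-4-oxobutanoic acid, via cyclic anhydride 35 (not isolated)
Conditions: (CF3CO)2O, 0 °C to rt; evaporate; MeOH, rt
Reagents that add atoms: methanol CO
Why: Trifluoroacetic anhydride gives the O-trifluoroacetyl cyclic anhydride, which methanol opens at the more electrophilic carbonyl next to the acyloxy carbon and then de-trifluoroacetylates, so the 1-methyl ester forms regioselectively with C2 untouched.

Step 25
Reactants: 36 (3R)-3-hydroxy-4-methoxy-4-oxobutanoic acid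
Product: 37 1-methyl 4-(prop-2-enyl) (2R)-2-hydroxybutanedioate
Conditions: allyl bromide, KHCO3, DMF, rt
Reagents that add atoms: allyl bromide C=CCBr
Why: Carboxylate O-alkylation under weakly basic conditions esterifies only the free acid and leaves the secondary alcohol and the methyl ester alone.

Step 26
Reactants: 37 1-methyl 4-(prop-2-enyl) (2R)-2-hydroxybutanedioate
Product: 39 3-tert-butyl 1-methyl 2-(prop-2-enyl) (1R,2S)-1-hydroxypropane-1,2,3-tricarboxylate, via dilithium alkoxide enolate 38 (not isolated)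
Conditions: LiN(SiMe3)2 (2.2 equiv), THF, −78 °C; BrCH2CO2t-Bu, −78 °C to −50 °C; AcOH
Reagents that add atoms: tert-butyl bromoacetate CC(C)(C)OC(=O)CBr
Why: In this Fráter–Seebach alkylation the chelated lithium alkoxide enolate is alkylated anti to the oxygen-bearing carbon, which sets the new centre as S and gives the (1R,2S) isocitrate configuration.

Step 27
Reactants: 39 3-tert-butyl 1-methyl 2-(prop-2-enyl) (1R,2S)-1-hydroxypropane-1,2,3-tricarboxylate
Product: 40 3-tert-butyl 1-methyl 2-(prop-2-enyl) (1R,2S)-1-(trimethylsilyloxy)propane-1,2,3-tricarboxylate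
Conditions: Me3SiCl, imidazole, CH2Cl2, 0 °C
Reagents that add atoms: chlorotrimethylsilane C[Si](C)(C)Cl
Why: Silylation gives the alkoxysilane needed as the oxygen partner in the reductive etherification and blocks lactonisation.

Step 28
Reactants: 33 albicanal; 40 3-tert-butyl 1-methyl 2-(prop-2-enyl) (1R,2S)-1-(trimethylsilyloxy)propane-1,2,3-tricarboxylate
Product: 41 3-tert-butyl 1-methyl 2-(prop-2-enyl) (1R,2S)-1-[drim-8(12)-en-11-yloxy]propane-1,2,3-tricarboxylate
Conditions: 40 (2 equiv), Et3SiH, Me3SiOTf (0.2 equiv), CH2Cl2, −78 °C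
Reagents that add atoms: none
Why: In this reductive etherification the aldehyde and silyl ether form an oxocarbenium ion that Et3SiH reduces to the hindered C11–O ether under non-basic conditions, which avoid retro-aldol and β-elimination of the isocitrate and break no bond at its stereocentres.

Step 29
Reactants: 41 3-tert-butyl 1-methyl 2-(prop-2-enyl) (1R,2S)-1-[drim-8(12)-en-11-yloxy]propane-1,2,3-tricarboxylate
Product: 42 (2S,3R)-2-[2-(tert-butoxy)-2-oxoethyl]-3-[drim-8(12)-en-11-yloxy]-4-methoxy-4-oxobutanoic acid (unit A acid)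
Conditions: Pd(PPh3)4 (5 mol%), N-methylaniline, THF, rt
Reagents that add atoms: none
Why: Zerovalent palladium ionises only the allyl ester to a π-allyl complex that the amine captures, a neutral deallylation that leaves tert-butyl and methyl esters and the exocyclic alkene alone.

Step 30
Reactants: 25 15-(tert-butyldimethylsilyloxy)drim-8(12)-en-11-al; 40 3-tert-butyl 1-methyl 2-(prop-2-enyl) (1R,2S)-1-(trimethylsilyloxy)propane-1,2,3-tricarboxylate
Product: 43 3-tert-butyl 1-methyl 2-(prop-2-enyl) (1R,2S)-1-{[15-(tert-butyldimethylsilyloxy)drim-8(12)-en-11-yl]oxy}propane-1,2,3-tricarboxylate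
Conditions: 40 (2 equiv), Et3SiH, Me3SiOTf (0.2 equiv), CH2Cl2, −78 °C
Reagents that add atoms: none
Why: The same reductive etherification as in step 28, with the remote neopentyl silyl ether stable to catalytic silyl triflate at −78 °C.

Step 31
Reactants: 43 3-tert-butyl 1-methyl 2-(prop-2-enyl) (1R,2S)-1-{[15-(tert-butyldimethylsilyloxy)drim-8(12)-en-11-yl]oxy}propane-1,2,3-tricarboxylate
Product: 44 3-tert-butyl 1-methyl 2-(prop-2-enyl) (1R,2S)-1-{[15-hydroxydrim-8(12)-en-11-yl]oxy}propane-1,2,3-tricarboxylate (unit B alcohol)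
Conditions: HF·pyridine, pyridine, THF, 0 °C to rt
Reagents that add atoms: none
Why: Buffered fluoride desilylation frees the 15-OH without harming the three esters, the ether or the exocyclic alkene.

Step 32
Reactants: 42 unit A acid; 44 unit B alcohol
Product: 46 fully protected dimer (central carboxyl of isocitrate A esterified by O-15′; 3-carboxyls as tert-butyl esters; central carboxyl of isocitrate B as allyl ester), via mixed anhydride 45 (not isolated)
Conditions: 2-methyl-6-nitrobenzoic anhydride, Et3N, DMAP (cat.), CH2Cl2, rt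
Reagents that add atoms: none
Why: Shiina esterification activates the hindered acid as a mixed aromatic anhydride that DMAP transfers to the neopentyl primary alcohol at room temperature, mild enough to limit epimerisation α to the acyl group.

Step 33
Reactants: 46 fully protected dimer
Product: 48 dimer with both 3-carboxyls free and the central carboxyl of isocitrate B still as allyl ester, via bis(trimethylsilyl) ester 47 (not isolated)
Conditions: Me3SiOTf, 2,6-lutidine, CH2Cl2, 0 °C; then pH 4 aqueous buffer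
Reagents that add atoms: none
Why: Buffered silyl triflate converts the tert-butyl esters into silyl esters with loss of isobutene and no free strong acid, so the exocyclic alkenes and the allyl and methyl esters should survive, and the silyl esters hydrolyse on work-up.

Step 34
Reactants: 48 dimer diacid allyl ester
Product: 49 target compound
Conditions: Pd(PPh3)4 (5 mol%), N-methylaniline, THF, rt
Reagents that add atoms: none
Why: Neutral zerovalent-palladium deallylation frees the last carboxyl without base, which would provoke β-elimination of the alkoxy group, and without touching the methyl esters or the alkenes.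

**Compound list**

1 | 5-chloropent-1-yne | C#CCCCCl | starting material
2 | (E)-(5-chloro-2-methylpent-1-enyl)dimethylalane | C[Al](C)/C=C(\C)CCCCl | intermediate
3 | (2E)-6-chloro-3-methylhex-2-en-1-ol | OC/C=C(\C)CCCCl | intermediate
4 | [(2S,3S)-3-(3-chloropropyl)-3-methyloxiran-2-yl]methanol | OC[C@@H]1O[C@@]1(C)CCCCl | intermediate
5 | tert-butyl{[(2S,3S)-3-(3-chloropropyl)-3-methyloxiran-2-yl]methoxy}dimethylsilane | CC(C)(C)[Si](C)(C)OC[C@@H]1O[C@@]1(C)CCCCl | intermediate
6 | (2S)-2-[(tert-butyldimethylsilyloxy)methyl]-5-chloro-2-methylpentanal | O=C[C@](C)(CO[Si](C)(C)C(C)(C)C)CCCCl | intermediate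
7 | triethyl 4-phosphonocrotonate (ethyl (2E)-4-(diethoxyphosphoryl)but-2-enoate) | CCOC(=O)/C=C/CP(=O)(OCC)OCC | starting material
8 | ethyl (2E,4E,6R)-6-[(tert-butyldimethylsilyloxy)methyl]-9-chloro-6-methylnona-2,4-dienoate | CCOC(=O)/C=C/C=C/[C@](C)(CO[Si](C)(C)C(C)(C)C)CCCCl | intermediate
9 | (2E,4E,6R)-6-[(tert-butyldimethylsilyloxy)methyl]-9-chloro-6-methylnona-2,4-dien-1-ol | OC/C=C/C=C/[C@](C)(CO[Si](C)(C)C(C)(C)C)CCCCl | intermediate
10 | (2E,4E,6R)-1-(benzyloxy)-6-[(tert-butyldimethylsilyloxy)methyl]-9-chloro-6-methylnona-2,4-diene | C(OCc1ccccc1)/C=C/C=C/[C@](C)(CO[Si](C)(C)C(C)(C)C)CCCCl | intermediate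
11 | methyl but-2-ynoate | CC#CC(=O)OC | starting material
12 | alkylmagnesium chloride derived from 10 (MgCl on the terminal carbon) | C(OCc1ccccc1)/C=C/C=C/[C@](C)(CO[Si](C)(C)C(C)(C)C)CCC[Mg]Cl | intermediate
13 | methyl (2E,7R,8E,10E)-12-(benzyloxy)-7-[(tert-butyldimethylsilyloxy)methyl]-3,7-dimethyldodeca-2,8,10-trienoate | C(OCc1ccccc1)/C=C/C=C/[C@](C)(CO[Si](C)(C)C(C)(C)C)CCC/C(C)=C/C(=O)OC | intermediate
14 | (2E,7R,8E,10E)-12-(benzyloxy)-7-[(tert-butyldimethylsilyloxy)methyl]-3,7-dimethyldodeca-2,8,10-trienoic acid | C(OCc1ccccc1)/C=C/C=C/[C@](C)(CO[Si](C)(C)C(C)(C)C)CCC/C(C)=C/C(=O)O | intermediate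
15 | (S)-4-benzyloxazolidin-2-one | O=C1OC[C@H](Cc2ccccc2)N1 | starting material
16 | mixed anhydride of 14 with pivalic acid | C(OCc1ccccc1)/C=C/C=C/[C@](C)(CO[Si](C)(C)C(C)(C)C)CCC/C(C)=C/C(=O)OC(=O)C(C)(C)C | intermediate
17 | (4S)-4-benzyl-3-[(2E,7R,8E,10E)-12-(benzyloxy)-7-[(tert-butyldimethylsilyloxy)methyl]-3,7-dimethyldodeca-2,8,10-trienoyl]oxazolidin-2-one | C(OCc1ccccc1)/C=C/C=C/[C@](C)(CO[Si](C)(C)C(C)(C)C)CCC/C(C)=C/C(=O)N1[C@@H](Cc2ccccc2)COC1=O | intermediate
18 | (4S)-4-benzyl-3-[12-(benzyloxy)-15-(tert-butyldimethylsilyloxy)-8αH-drim-6-en-11-oyl]oxazolidin-2-one (5α-H, 9α-H, 10β-CH3, 4β-CH3, C12 β) | C(OCc1ccccc1)[C@H]1C=C[C@H]2[C@](C)(CO[Si](C)(C)C(C)(C)C)CCC[C@]2(C)[C@H]1C(=O)N1[C@@H](Cc2ccccc2)COC1=O | intermediate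
19 | (4S)-4-benzyl-3-[15-(tert-butyldimethylsilyloxy)-12-hydroxy-8αH-driman-11-oyl]oxazolidin-2-one | OC[C@H]1CC[C@H]2[C@](C)(CO[Si](C)(C)C(C)(C)C)CCC[C@]2(C)[C@H]1C(=O)N1[C@@H](Cc2ccccc2)COC1=O | intermediate
20 | 15-(tert-butyldimethylsilyloxy)-8αH-driman-11,12-olide (C11 carbonyl, cis-fused) | O1C[C@H]2CC[C@H]3[C@](C)(CO[Si](C)(C)C(C)(C)C)CCC[C@]3(C)[C@H]2C1=O | intermediate
21 | 15-(tert-butyldimethylsilyloxy)-12-(phenylselanyl)-8αH-driman-11-oic acid | c1ccccc1[Se]C[C@H]1CC[C@H]2[C@](C)(CO[Si](C)(C)C(C)(C)C)CCC[C@]2(C)[C@H]1C(=O)O | intermediate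
22 | 15-(tert-butyldimethylsilyloxy)-12-(phenylselanyl)-8αH-driman-11-ol | c1ccccc1[Se]C[C@H]1CC[C@H]2[C@](C)(CO[Si](C)(C)C(C)(C)C)CCC[C@]2(C)[C@H]1CO | intermediate
23 | Se-oxide of 22 | O=[Se](c1ccccc1)C[C@H]1CC[C@H]2[C@](C)(CO[Si](C)(C)C(C)(C)C)CCC[C@]2(C)[C@H]1CO | intermediate
24 | 15-(tert-butyldimethylsilyloxy)drim-8(12)-en-11-ol | C=C1CC[C@H]2[C@](C)(CO[Si](C)(C)C(C)(C)C)CCC[C@]2(C)[C@H]1CO | intermediate
25 | 15-(tert-butyldimethylsilyloxy)drim-8(12)-en-11-al | C=C1CC[C@H]2[C@](C)(CO[Si](C)(C)C(C)(C)C)CCC[C@]2(C)[C@H]1C=O | intermediate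
26 | 15-hydroxy-8αH-driman-11,12-olide | O1C[C@H]2CC[C@H]3[C@](C)(CO)CCC[C@]3(C)[C@H]2C1=O | intermediate
27 | O-phenyl thionocarbonate of 26 at O-15 | O1C[C@H]2CC[C@H]3[C@](C)(COC(=S)Oc4ccccc4)CCC[C@]3(C)[C@H]2C1=O | intermediate
28 | 8αH-driman-11,12-olide | O1C[C@H]2CC[C@H]3C(C)(C)CCC[C@]3(C)[C@H]2C1=O | intermediate
29 | 12-(phenylselanyl)-8αH-driman-11-oic acid | c1ccccc1[Se]C[C@H]1CC[C@H]2C(C)(C)CCC[C@]2(C)[C@H]1C(=O)O | intermediate
30 | 12-(phenylselanyl)-8αH-driman-11-ol | c1ccccc1[Se]C[C@H]1CC[C@H]2C(C)(C)CCC[C@]2(C)[C@H]1CO | intermediate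
31 | Se-oxide of 30 | O=[Se](c1ccccc1)C[C@H]1CC[C@H]2C(C)(C)CCC[C@]2(C)[C@H]1CO | intermediate
32 | (+)-albicanol, [(1S,4aS,8aS)-5,5,8a-trimethyl-2-methylidenedecahydronaphthalen-1-yl]methanol | C=C1CC[C@H]2C(C)(C)CCC[C@]2(C)[C@H]1CO | intermediate
33 | albicanal (drim-8(12)-en-11-al) | C=C1CC[C@H]2C(C)(C)CCC[C@]2(C)[C@H]1C=O | intermediate
34 | (R)-malic acid | O[C@@H](C(=O)O)CC(=O)O | starting material
35 | (R)-O-trifluoroacetylmalic anhydride | FC(F)(F)C(=O)O[C@@H]1CC(=O)OC1=O | intermediate
36 | (3R)-3-hydroxy-4-methoxy-4-oxobutanoic acid | O[C@@H](C(=O)OC)CC(=O)O | intermediate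
37 | 1-methyl 4-(prop-2-enyl) (2R)-2-hydroxybutanedioate | O[C@@H](C(=O)OC)CC(=O)OCC=C | intermediate
38 | dilithium alkoxide enolate of 37 | [Li+].[Li+].[O-][C@@H](C(=O)OC)/C=C(\[O-])OCC=C | intermediate
39 | 3-tert-butyl 1-methyl 2-(prop-2-enyl) (1R,2S)-1-hydroxypropane-1,2,3-tricarboxylate | O[C@@H](C(=O)OC)[C@H](CC(=O)OC(C)(C)C)C(=O)OCC=C | intermediate
40 | 3-tert-butyl 1-methyl 2-(prop-2-enyl) (1R,2S)-1-(trimethylsilyloxy)propane-1,2,3-tricarboxylate | C[Si](C)(C)O[C@@H](C(=O)OC)[C@H](CC(=O)OC(C)(C)C)C(=O)OCC=C | intermediate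
41 | 3-tert-butyl 1-methyl 2-(prop-2-enyl) (1R,2S)-1-[drim-8(12)-en-11-yloxy]propane-1,2,3-tricarboxylate | C=C1CC[C@H]2C(C)(C)CCC[C@]2(C)[C@H]1CO[C@@H](C(=O)OC)[C@H](CC(=O)OC(C)(C)C)C(=O)OCC=C | intermediate
42 | unit A acid: 41 with the central (2-) carboxyl free | C=C1CC[C@H]2C(C)(C)CCC[C@]2(C)[C@H]1CO[C@@H](C(=O)OC)[C@H](CC(=O)OC(C)(C)C)C(=O)O | intermediate
43 | 3-tert-butyl 1-methyl 2-(prop-2-enyl) (1R,2S)-1-{[15-(tert-butyldimethylsilyloxy)drim-8(12)-en-11-yl]oxy}propane-1,2,3-tricarboxylate | C=C1CC[C@H]2[C@](C)(CO[Si](C)(C)C(C)(C)C)CCC[C@]2(C)[C@H]1CO[C@@H](C(=O)OC)[C@H](CC(=O)OC(C)(C)C)C(=O)OCC=C | intermediate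
44 | unit B alcohol: 3-tert-butyl 1-methyl 2-(prop-2-enyl) (1R,2S)-1-{[15-hydroxydrim-8(12)-en-11-yl]oxy}propane-1,2,3-tricarboxylate | C=C1CC[C@H]2[C@](C)(CO)CCC[C@]2(C)[C@H]1CO[C@@H](C(=O)OC)[C@H](CC(=O)OC(C)(C)C)C(=O)OCC=C | intermediate
45 | mixed anhydride of 42 with 2-methyl-6-nitrobenzoic acid | C=C1CC[C@H]2C(C)(C)CCC[C@]2(C)[C@H]1CO[C@@H](C(=O)OC)[C@H](CC(=O)OC(C)(C)C)C(=O)OC(=O)c1c(C)cccc1[N+](=O)[O-] | intermediate
46 | fully protected dimer (both 3-carboxyls tert-butyl esters; central carboxyl of isocitrate B allyl ester) | C=C1CC[C@H]2C(C)(C)CCC[C@]2(C)[C@H]1CO[C@@H](C(=O)OC)[C@H](CC(=O)OC(C)(C)C)C(=O)OC[C@]1(C)CCC[C@]2(C)[C@@H](CO[C@@H](C(=O)OC)[C@H](CC(=O)OC(C)(C)C)C(=O)OCC=C)C(=C)CC[C@@H]12 | intermediate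
47 | bis(trimethylsilyl) ester corresponding to 46 | C=C1CC[C@H]2C(C)(C)CCC[C@]2(C)[C@H]1CO[C@@H](C(=O)OC)[C@H](CC(=O)O[Si](C)(C)C)C(=O)OC[C@]1(C)CCC[C@]2(C)[C@@H](CO[C@@H](C(=O)OC)[C@H](CC(=O)O[Si](C)(C)C)C(=O)OCC=C)C(=C)CC[C@@H]12 | intermediate
48 | dimer with both 3-carboxyls free and the central carboxyl of isocitrate B as allyl ester | C=C1CC[C@H]2C(C)(C)CCC[C@]2(C)[C@H]1CO[C@@H](C(=O)OC)[C@H](CC(=O)O)C(=O)OC[C@]1(C)CCC[C@]2(C)[C@@H](CO[C@@H](C(=O)OC)[C@H](CC(=O)O)C(=O)OCC=C)C(=C)CC[C@@H]12 | intermediate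
49 | target: albicanol 11-O-[(1R,2S)-isocitrate 1-methyl ester] whose central carboxyl is esterified by O-15′ of 15-hydroxyalbicanol 11-O-[(1R,2S)-isocitrate 1-methyl ester] | C=C1CC[C@H]2C(C)(C)CCC[C@]2(C)[C@H]1CO[C@@H](C(=O)OC)[C@H](CC(=O)O)C(=O)OC[C@]1(C)CCC[C@]2(C)[C@@H](CO[C@@H](C(=O)OC)[C@H](CC(=O)O)C(=O)O)C(=C)CC[C@@H]12 | target

**Step count and risks**

Total step count: 34. Longest linear sequence: 24 steps (steps 1–12, 17–23, 28, 29, 32, 33, 34).

Steps most likely to fail:

1. Step 11. The β,β-disubstituted enoyl imide may be too unreactive toward Lewis-acid activation, the dienyl benzyl ether may ionise, or endo/trans selectivity may erode. The fallback sets out from 13 and uses a thermal cycloaddition of the methyl ester itself (toluene, BHT, 170 °C, sealed tube), with stereocontrol passing from an auxiliary to the C4 centre (methyl axial, silyloxymethyl equatorial in the chair-like tether). This should give the methyl 12-(benzyloxy)-15-(tert-butyldimethylsilyloxy)-8αH-drim-6-en-11-oate F1. Hydrogenation and hydrogenolysis (H2, Pd/C) would give the hydroxy ester F2, which lactonises (TsOH cat., toluene, 80 °C) with loss of methanol and rejoins the route at 20, where minor diastereomers would be removed.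

2. Step 28 (and its twin, step 30). Oxocarbenium formation between the hindered aldehyde and the weakly nucleophilic α-silyloxy ester may be slow, allowing self-reduction of the aldehyde, migration of the exocyclic double bond into conjugation, or epimerisation at C9. The fallback replaces reductive etherification by SN2 O-alkylation. From 32, Tf2O and 2,6-di-tert-butyl-4-methylpyridine (CH2Cl2, −78 °C) would give albicanyl triflate F3, which alkylates the free hydroxy triester 39 under the same hindered, non-nucleophilic base (CH2Cl2, rt) and returns to the route at 41. In the same way 24 would give the 15-silyloxy triflate F4, which returns at 43.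

3. Step 32. Acylation of the neopentyl alcohol may be slow enough for the activated acyl group to lose the β-alkoxy group (elimination to an aconitate) or to epimerise at the α-carbon. The fallback inverts the polarity and avoids acyl activation. From 44, Tf2O and 2,6-lutidine (CH2Cl2, −78 °C) would give the neopentyl triflate F5, which the caesium carboxylate of 42 (CsHCO3, DMF, 50 °C) displaces at C15′ by carboxylate O-alkylation, returning to the route at 46.

Further compounds
F1 | step 11 | methyl 12-(benzyloxy)-15-(tert-butyldimethylsilyloxy)-8αH-drim-6-en-11-oate | C(OCc1ccccc1)[C@H]1C=C[C@H]2[C@](C)(CO[Si](C)(C)C(C)(C)C)CCC[C@]2(C)[C@H]1C(=O)OC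
F2 | step 11 | methyl 15-(tert-butyldimethylsilyloxy)-12-hydroxy-8αH-driman-11-oate | OC[C@H]1CC[C@H]2[C@](C)(CO[Si](C)(C)C(C)(C)C)CCC[C@]2(C)[C@H]1C(=O)OC
F3 | step 28 | drim-8(12)-en-11-yl trifluoromethanesulfonate (albicanyl triflate) | C=C1CC[C@H]2C(C)(C)CCC[C@]2(C)[C@H]1COS(=O)(=O)C(F)(F)F
F4 | step 28 | 15-(tert-butyldimethylsilyloxy)drim-8(12)-en-11-yl trifluoromethanesulfonate | C=C1CC[C@H]2[C@](C)(CO[Si](C)(C)C(C)(C)C)CCC[C@]2(C)[C@H]1COS(=O)(=O)C(F)(F)F
F5 | step 32 | 15-O-trifluoromethanesulfonate of unit B alcohol 44 | C=C1CC[C@H]2[C@](C)(COS(=O)(=O)C(F)(F)F)CCC[C@]2(C)[C@H]1CO[C@@H](C(=O)OC)[C@H](CC(=O)OC(C)(C)C)C(=O)OCC=C
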